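Time is the first setting one would turn, and by hand a longer run gives more left-handed product. The readings show two clocks. Left-handed substrate in the green run falls between 10.0 s and 20.0 s with a constant, as read, of 0.0528 s⁻¹, while the remainder, meaning what was charged less c(left-handed product) and c(left-handed substrate), falls in the same run between 40.0 s and 80.0 s with 0.0103 s⁻¹. That is slower than the first constant, so in the green run, after the opening seconds, we take racemization as the rate-limiting step.

The second setting, the loading of racemization catalyst, should then act as time does, so we carry one quantity, the green time: the time the green run needs to reach the same product of loading and time. Equal green time should mean equal c(left-handed product) + c(left-handed substrate). The ochre run at 80.0 s has a green time of 43.3 s and reads 3.3 percentage points above green at 40.0 s, which is the accuracy we claim. Partner and free catalyst stay at one setting in these flasks, so the readings do not show what turning them does.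

common to all: left-handed substrate 0.50 M; right-handed substrate 0.50 M; free catalyst 1.6 mol%
- violet: partner 2.5 equiv; racemization catalyst 0.76 mol%; run made earlier
- ochre: partner 2.5 equiv; racemization catalyst 1.3 mol%; run made earlier
- green: partner 2.5 equiv; racemization catalyst 2.4 mol%; run made earlier
- Tuesday's: partner 2.50 equiv; racemization catalyst 0.6 mol%; time 2.5 min
- Saturday's: partner 2.50 equiv; racemization catalyst 1.2 mol%; time 2.5 min
- Thursday's: partner 2.50 equiv; racemization catalyst 2.5 mol%; time 2.5 min

| run | time / s | left-handed product / % | left-handed substrate / % |
|---|---|---|---|
| violet | 10.0 | 34.5 | 16.2 |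
| violet | 12.0 | 37.7 | 14.4 |
| violet | 20.0 | 45.9 | 8.5 |
| violet | 40.0 | 55.4 | 3.4 |
| violet | 80.0 | 64.1 | 1.9 |
| ochre | 15.0 | 42.4 | 11.6 |
| ochre | 30.0 | 53.2 | 7.4 |
| ochre | 50.0 | 61.7 | 5.5 |
| ochre | 60.0 | 65.4 | 4.7 |
| ochre | 80.0 | 70.2 | 4.3 |
| green | 10.0 | 36.4 | 19.5 |
| green | 12.0 | 38.8 | 16.1 |
| green | 20.0 | 48.5 | 11.5 |
| green | 40.0 | 63.2 | 8.0 |
| green | 80.0 | 77.1 | 3.8 |

(each reading ± 0.5 percentage points)

1. [left-handed product] at the end for Tuesday's, Saturday's, Thursday's, in this order
2. the course of these numbers from the first flask to the last (rises all the way / rises, then falls / falls, then rises / falls all the way / hardly changes)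

- free catalyst is single-handed; left-handed substrate and right-handed substrate are mirror images of each other, charged as a racemate, each of them at the stated concentration
- "hardly changes" means that all values lie within two and a half points (for a concentration: within two and a half percent of the largest)

Our reckoning, for the sum of the two left-handed species at 2.5 min:

Tuesday's: 37.5 s, against green at 40.0 s: 71.2%

Saturday's: 75.0 s, against green at 80.0 s: 80.9%

Thursday's: 156 s, past the last reading, so the remainder is carried on with the green constant: 91.3%

The forecast gives the product itself, not our sum: 0.7 M, 0.81 M and 0.88 M, so rises all the way, on a racemization constant “about linear in catalyst”.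

The flasks end at 0.690 M, 0.783 M and 0.864 M of left-handed product, so rises all the way, and the forecast stands within its tolerance.

    partner + free catalyst + right-handed substrate → free catalyst + right-handed product (k = 0.440 L² mol⁻² s⁻¹)
    racemization catalyst ⇌ dormant form (K = 1.60, k = 0.00480 s⁻¹)
    left-handed substrate + racemization catalyst ⇌ right-handed substrate + racemization catalyst, rate k3*[racemization catalyst]*[left-handed substrate] forward; the back reaction follows from the equilibrium constant (k = 2.30 L mol⁻¹ s⁻¹)
    partner + free catalyst + left-handed substrate → free catalyst + left-handed product (k = 14.0 L² mol⁻² s⁻¹)

Tuesday's flask still holds 18.8% right-handed substrate and 10.7% right-handed product at 2.50 min, both inside our remainder. At its green time of 37.5 s, Tuesday's flask ends with a sum of 70.5%, beside green's 71.2% at 40.0 s. Thursday's flask at 1.25 min has a green time of 78.1 s and holds 80.9%, beside green's 80.9% at 80.0 s. At 2.50 min, with its green time of 156 s past the last reading, Thursday's flask holds 88.5%, against the 91.3% we carried on.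

The readings were generated by integration from invented constants; the scatter is artificial.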